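**Retrosynthetic overview**
- The β-hydroxy ketone is the decarboxylative ring-opening product of a (6R)-3-benzyl-6-(2-arylethyl)-4-hydroxy-5,6-dihydro-2-pyrone (lactone C4 becomes the ketone C3, lactone C6 becomes the carbinol C5); O-debenzylation follows in the same pot.
- The C1–C2 bond comes from reductive alkylation of the dihydropyrone C3 with unprotected 3,4-dihydroxy-5-methoxybenzaldehyde.
- The only stereocenter comes from enantioselective dearomative hydrogenation of the C5=C6 bond of a 6-(2-arylethyl)-4-hydroxy-2-pyrone (key step).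
- The C6–C7 bond comes from alkylation of the dianion of triacetic acid lactone with 4-benzyloxy-3-methoxybenzyl bromide.
- No ring is built: both benzene rings and the pyrone ring are bought; the pyrone ring is dearomatised (step 3) and opened (step 5).

Assumption: with the (S)-ligand, hydrogen is taken to add to the face that gives the (6R)-lactone; I could not fix the sense of induction from memory, so if it is the opposite, the (R)-ligand is used and nothing else changes.

**Step 1**
Reactants: 1 4-(benzyloxy)-3-methoxybenzyl alcohol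
Product: 2 4-(benzyloxy)-3-methoxybenzyl bromide
Conditions: PBr3 (0.4 equiv), Et2O, 0 °C; used crude
Reagents that add atoms: phosphorus tribromide, BrP(Br)Br
Why: The alcohol is activated as a bromophosphite and displaced by bromide at the benzylic carbon (SN2, PBr3 bromination); the aryl ethers are inert at 0 °C.

**Step 2**
Reactants: 3 4-hydroxy-6-methyl-2H-pyran-2-one (triacetic acid lactone); 2 4-(benzyloxy)-3-methoxybenzyl bromide
Product: 5 6-[2-(4-benzyloxy-3-methoxyphenyl)ethyl]-4-hydroxy-2H-pyran-2-one, via pyrone dianion 4 (not isolated)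
Conditions: LiN(i-Pr)2 (2.3 equiv), THF/HMPA, −78 °C; then 2, −78 → 0 °C; aq. HCl
Reagents that add atoms: none
Why: The second equivalent of base removes a proton from the C6-methyl group of the lithium pyronate (lateral, vinylogous deprotonation), and the dianion reacts with the benzylic bromide at this most nucleophilic terminal carbon (dianion SN2 alkylation), leaving O4 and C3 untouched.

**Step 3 (key step)**
Reactants: 5 6-[2-(4-benzyloxy-3-methoxyphenyl)ethyl]-4-hydroxy-2H-pyran-2-one
Product: 6 (6R)-6-[2-(4-benzyloxy-3-methoxyphenyl)ethyl]-4-hydroxy-5,6-dihydro-2H-pyran-2-one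
Conditions: H2 (60 bar), [Ru(OAc)2((S)-MeO-BIPHEP)] (1 mol%), HBF4·OEt2 (2 mol%), MeOH, 60 °C, stopped at 1 equiv H2 (MeO-BIPHEP = (6,6'-dimethoxybiphenyl-2,2'-diyl)bis(diphenylphosphine))
Reagents that add atoms: none
Why: Catalytic asymmetric dearomative hydrogenation of a 6-alkyl-4-hydroxy-2-pyrone: the cationic divalent ruthenium diphosphine complex adds H2 to one enantioface of the C5=C6 bond only, which sets C6 as R, while the remaining enolised β-keto lactone, the benzyl ether and the arene react much more slowly.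

**Step 4**
Reactants: 6 (6R)-6-[2-(4-benzyloxy-3-methoxyphenyl)ethyl]-4-hydroxy-5,6-dihydro-2H-pyran-2-one; 7 3,4-dihydroxy-5-methoxybenzaldehyde (5-hydroxyvanillin)
Product: 9 (6R)-6-[2-(4-benzyloxy-3-methoxyphenyl)ethyl]-3-(3,4-dihydroxy-5-methoxybenzyl)-4-hydroxy-5,6-dihydro-2H-pyran-2-one, via benzylidene dione 8 (not isolated)
Conditions: Hantzsch ester (1.1 equiv), L-proline (20 mol%), EtOH, 25 °C, Ar
Reagents that add atoms: none
Why: Organocatalytic three-component reductive alkylation: proline-mediated Knoevenagel condensation at the acidic C3 gives 8, which is reduced at once by conjugate hydride transfer from the Hantzsch ester before a second lactone can add; free phenols are tolerated and C6 is not involved.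

**Step 5**
Reactants: 9 (6R)-6-[2-(4-benzyloxy-3-methoxyphenyl)ethyl]-3-(3,4-dihydroxy-5-methoxybenzyl)-4-hydroxy-5,6-dihydro-2H-pyran-2-one
Product: 12 (5R)-1-(3,4-dihydroxy-5-methoxyphenyl)-5-hydroxy-7-(4-hydroxy-3-methoxyphenyl)heptan-3-one, via keto acid 10 (not isolated), via benzyl ether 11 (not isolated)
Conditions: 1,4-dioxane/H2O (1:1), degassed, 90 °C; then Pd/C (10%), H2 (1 atm), 25 °C
Reagents that add atoms: none
Why: Water adds to the lactone carbonyl of the keto tautomer (acyl–oxygen cleavage, so the C–O bond at the stereocenter is never broken and the water oxygen leaves in CO2), the β-keto acid 10 decarboxylates (decarboxylative ring opening, as known for the 6-methyl parent lactone in hot water), and Pd/C hydrogenolysis then removes the benzyl ether without touching the ketone or the secondary alcohol.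

**Compound list**
1 | 4-(benzyloxy)-3-methoxybenzyl alcohol | COc1cc(CO)ccc1OCc1ccccc1 | starting material
2 | 4-(benzyloxy)-3-methoxybenzyl bromide | COc1cc(CBr)ccc1OCc1ccccc1 | intermediate
3 | 4-hydroxy-6-methyl-2H-pyran-2-one (triacetic acid lactone) | CC1=CC(O)=CC(=O)O1 | starting material
4 | dilithium salt of the O4,C7-dianion of 3 | [Li+].[Li+].[CH2-]C1=CC([O-])=CC(=O)O1 | intermediate
5 | 6-[2-(4-benzyloxy-3-methoxyphenyl)ethyl]-4-hydroxy-2H-pyran-2-one | O=C1C=C(O)C=C(CCc2ccc(OCc3ccccc3)c(OC)c2)O1 | intermediate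
6 | (6R)-6-[2-(4-benzyloxy-3-methoxyphenyl)ethyl]-4-hydroxy-5,6-dihydro-2H-pyran-2-one | O=C1C=C(O)C[C@@H](CCc2ccc(OCc3ccccc3)c(OC)c2)O1 | intermediate
7 | 3,4-dihydroxy-5-methoxybenzaldehyde | COc1cc(C=O)cc(O)c1O | starting material
8 | (6R)-6-[2-(4-benzyloxy-3-methoxyphenyl)ethyl]-3-(3,4-dihydroxy-5-methoxybenzylidene)dihydro-2H-pyran-2,4(3H)-dione | O=C1C(=Cc2cc(O)c(O)c(OC)c2)C(=O)C[C@@H](CCc2ccc(OCc3ccccc3)c(OC)c2)O1 | intermediate
9 | (6R)-6-[2-(4-benzyloxy-3-methoxyphenyl)ethyl]-3-(3,4-dihydroxy-5-methoxybenzyl)-4-hydroxy-5,6-dihydro-2H-pyran-2-one | O=C1C(Cc2cc(O)c(O)c(OC)c2)=C(O)C[C@@H](CCc2ccc(OCc3ccccc3)c(OC)c2)O1 | intermediate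
10 | (5R)-7-(4-benzyloxy-3-methoxyphenyl)-2-(3,4-dihydroxy-5-methoxybenzyl)-5-hydroxy-3-oxoheptanoic acid (C2 epimers) | OC(=O)C(Cc1cc(O)c(O)c(OC)c1)C(=O)C[C@H](O)CCc1ccc(OCc2ccccc2)c(OC)c1 | intermediate
11 | (5R)-7-(4-benzyloxy-3-methoxyphenyl)-1-(3,4-dihydroxy-5-methoxyphenyl)-5-hydroxyheptan-3-one | COc1cc(CC[C@@H](O)CC(=O)CCc2cc(O)c(O)c(OC)c2)ccc1OCc1ccccc1 | intermediate
12 | (5R)-1-(3,4-dihydroxy-5-methoxyphenyl)-5-hydroxy-7-(4-hydroxy-3-methoxyphenyl)heptan-3-one | COc1cc(CC[C@@H](O)CC(=O)CCc2cc(O)c(O)c(OC)c2)ccc1O | target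

**Totals**
Total step count: 5. Longest linear sequence: 5 steps (from 1; compounds 3 and 7 enter at steps 2 and 4).

**Three steps most likely to fail**

Step 3 (enantioselectivity, sense of induction, over-reduction of the β-keto lactone). The fallback sets out from bromide 2 and comes back at 6; the stereocenter is then set by ketone hydrogenation instead of pyrone hydrogenation. Bromide 2 alkylates the dianion of methyl acetoacetate (NaH, then n-BuLi, THF, 0 °C) at the terminal carbon to give methyl 5-(4-benzyloxy-3-methoxyphenyl)-3-oxopentanoate F1. Noyori hydrogenation with [RuCl2((R)-BINAP)] (H2, MeOH) gives methyl (3R)-5-(4-benzyloxy-3-methoxyphenyl)-3-hydroxypentanoate F2. Claisen condensation with excess LiCH2CO2t-Bu (THF, −78 → −20 °C) gives tert-butyl (5R)-7-(4-benzyloxy-3-methoxyphenyl)-5-hydroxy-3-oxoheptanoate F3, and CF3CO2H in CH2Cl2 closes the ring to 6.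

Step 4 (sluggish Knoevenagel condensation of the electron-rich free-catechol aldehyde, bis-adduct formation). The fallback sets out from aldehyde 7 and comes back at 9; the C–C bond is made by 1,6-addition to a quinone methide instead of condensation and hydride transfer. NaBH4 in MeOH reduces 7 to 5-(hydroxymethyl)-3-methoxybenzene-1,2-diol F4. Warming F4 with 6 in H2O/EtOH with catalytic AcOH ionises it to the para-quinone methide 2-hydroxy-6-methoxy-4-methylidenecyclohexa-2,5-dien-1-one F5, which is trapped in the flask by the enol carbon C3 of 6 to give 9.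

Step 5 (slow opening of the 3-substituted enol lactone, or dehydration of the β-hydroxy ketone to the enone at 90 °C). The fallback sets out from 6 and comes back at 12; decarboxylation is done before the second aryl unit is attached. Lactone 6 is heated alone in 1,4-dioxane/H2O (the direct analogue of the known 6-methyl case) to give (4R)-6-(4-benzyloxy-3-methoxyphenyl)-4-hydroxyhexan-2-one F6. Pyrrolidine/AcOH-mediated Claisen–Schmidt condensation of the methyl group with 7 (THF, 25 °C) gives (1E,5R)-7-(4-benzyloxy-3-methoxyphenyl)-1-(3,4-dihydroxy-5-methoxyphenyl)-5-hydroxyhept-1-en-3-one F7. H2 with Pd/C in EtOAc/MeOH then saturates the enone and removes the benzyl group to give 12.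

**Further compounds**
F1 | step 3 | methyl 5-(4-benzyloxy-3-methoxyphenyl)-3-oxopentanoate | COC(=O)CC(=O)CCc1ccc(OCc2ccccc2)c(OC)c1
F2 | step 3 | methyl (3R)-5-(4-benzyloxy-3-methoxyphenyl)-3-hydroxypentanoate | COC(=O)C[C@H](O)CCc1ccc(OCc2ccccc2)c(OC)c1
F3 | step 3 | tert-butyl (5R)-7-(4-benzyloxy-3-methoxyphenyl)-5-hydroxy-3-oxoheptanoate | CC(C)(C)OC(=O)CC(=O)C[C@H](O)CCc1ccc(OCc2ccccc2)c(OC)c1
F4 | step 4 | 5-(hydroxymethyl)-3-methoxybenzene-1,2-diol | COc1cc(CO)cc(O)c1O
F5 | step 4 | 2-hydroxy-6-methoxy-4-methylidenecyclohexa-2,5-dien-1-one | C=C1C=C(O)C(=O)C(OC)=C1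
F6 | step 5 | (4R)-6-(4-benzyloxy-3-methoxyphenyl)-4-hydroxyhexan-2-one | CC(=O)C[C@H](O)CCc1ccc(OCc2ccccc2)c(OC)c1
F7 | step 5 | (1E,5R)-7-(4-benzyloxy-3-methoxyphenyl)-1-(3,4-dihydroxy-5-methoxyphenyl)-5-hydroxyhept-1-en-3-one | COc1cc(CC[C@@H](O)CC(=O)/C=C/c2cc(O)c(O)c(OC)c2)ccc1OCc1ccccc1
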